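**Retrosynthetic overview**
1. (M)-Bisoflavolin C ⇒ its tetra-O-methyl ether; the four methyl ethers are cleaved last and the C3'–C8'' axis is resolved only at the end.
2. Key disconnection: C3–C1' together with O1–C2 of pyranone ring C, back to an open-chain ortho-hydroxyaryl enaminone (ring A plus C4–C3–C2–NMe2) and the arenediazonium salt of ring B, which already carries the second isoflavone.
3. Enabling feature: C3 of ring C is the α-carbon of the vinylogous ester O1–C2=C3–C4=O. With NMe2 in place of O1 at C2 this carbon accepts an aryl radical, and the ring A phenol oxygen then closes ring C on C2 with loss of HNMe2.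
4. Diazonium salt ⇐ aniline ⇐ nitro biaryl ⇐ Suzuki–Miyaura coupling at C8'' (the axis bond) of 8-iodo-7-O-methylformononetin with a nitroarylboronic acid; C8'' is iodinated on purchased formononetin.
5. Ring order: rings A', C', B' come with formononetin; ring B is attached at C8''; ring A comes with paeonol; ring C is formed last, in the key step.

Key step: step 7

Remark (assumption): the SMILES shows no descriptor for the C3'–C8'' biaryl axis, the only stereogenic element; since only 4'-OH, 7''-OH and ring oxygen O1'' flank it, the axis is assumed to turn at cross-coupling temperatures, so the skeleton is built without axial control and the (M) form is taken in the last step; SMILES below therefore carry no axial descriptor.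

Locants: isoflavone unit 1 = rings A and C (positions 2–8a) and ring B (1'–6'); isoflavone unit 2 = rings A' and C' (positions 2''–8a'') and ring B' (1'''–6''').

**Route**

Step 1
Reactants: 1 formononetin (7-hydroxy-3-(4-methoxyphenyl)-4H-chromen-4-one)
Product: 2 7-hydroxy-8-iodo-3-(4-methoxyphenyl)-4H-chromen-4-one
Conditions: NIS (1.05 equiv), DMF, 0 °C to rt, dark
Reagents that add atoms: N-iodosuccinimide, O=C1CCC(=O)N1I
Why: Electrophilic aromatic iodination of a 7-hydroxychromone should go to C8, the position between the phenol and O1 that corresponds to C1 of 2-naphthol, while the anisole ring B' and the electron-poor C2=C3 bond are far less reactive.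

Step 2
Reactants: 2 7-hydroxy-8-iodo-3-(4-methoxyphenyl)-4H-chromen-4-one
Product: 3 8-iodo-7-methoxy-3-(4-methoxyphenyl)-4H-chromen-4-one
Conditions: MeI (1.5 equiv), K2CO3 (2 equiv), acetone, 50 °C
Reagents that add atoms: iodomethane, CI
Why: Williamson ether synthesis on the only acidic hydroxyl, under carbonate conditions that leave the pyranone and the aryl iodide untouched.

Step 3
Reactants: 3 8-iodo-7-methoxy-3-(4-methoxyphenyl)-4H-chromen-4-one; 4 (2-methoxy-5-nitrophenyl)boronic acid
Product: 5 7-methoxy-8-(2-methoxy-5-nitrophenyl)-3-(4-methoxyphenyl)-4H-chromen-4-one (axis unresolved)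
Conditions: Pd(OAc)2 (5 mol %), SPhos (10 mol %), K3PO4 (3 equiv), toluene/H2O (10:1), 90 °C
Reagents that add atoms: none
Why: Suzuki–Miyaura coupling in which the bulky dialkylbiarylphosphine gives a monoligated zerovalent palladium that inserts into the doubly ortho-flanked carbon–iodine bond and accepts an ortho-substituted boronic acid, while the nitro group and, under the mild biphasic phosphate base, the pyranone are tolerated.

Step 4
Reactants: 5 7-methoxy-8-(2-methoxy-5-nitrophenyl)-3-(4-methoxyphenyl)-4H-chromen-4-one
Product: 6 8-(5-amino-2-methoxyphenyl)-7-methoxy-3-(4-methoxyphenyl)-4H-chromen-4-one (axis unresolved)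
Conditions: Fe powder (5 equiv), NH4Cl (5 equiv), EtOH/THF/H2O, 70 °C
Reagents that add atoms: none
Why: Béchamp-type reduction with iron is selective for the nitro group and should not touch the chromone enone or the aryl ethers, which catalytic hydrogenation over palladium could.

Step 5
Reactants: 6 8-(5-amino-2-methoxyphenyl)-7-methoxy-3-(4-methoxyphenyl)-4H-chromen-4-one
Product: 7 4-methoxy-3-[7-methoxy-3-(4-methoxyphenyl)-4-oxo-4H-chromen-8-yl]benzenediazonium tetrafluoroborate (axis unresolved)
Conditions: tBuONO (1.5 equiv), HBF4 (48 % aq., 2.2 equiv), MeCN, 0 °C; precipitation with Et2O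
Reagents that add atoms: tert-butyl nitrite, CC(C)(C)ON=O; tetrafluoroboric acid, [H+].F[B-](F)(F)F
Why: Diazotization of the aniline with an alkyl nitrite and HBF4 gives a para-alkoxy-stabilized arenediazonium tetrafluoroborate that should precipitate and can be stored cold, and the acid-stable chromone is not affected.

Step 6
Reactants: 8 paeonol (1-(2-hydroxy-4-methoxyphenyl)ethan-1-one)
Product: 9 (E)-3-(dimethylamino)-1-(2-hydroxy-4-methoxyphenyl)prop-2-en-1-one
Conditions: DMF-DMA (1.5 equiv), toluene, 100 °C
Reagents that add atoms: N,N-dimethylformamide dimethyl acetal, COC(OC)N(C)C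
Why: Enaminone formation by condensation of the methyl ketone with an amide acetal gives the E push-pull alkene, and the hydrogen-bonded ortho phenol stays free for the later ring closure.

Step 7
Reactants: 7 4-methoxy-3-[7-methoxy-3-(4-methoxyphenyl)-4-oxo-4H-chromen-8-yl]benzenediazonium tetrafluoroborate (1 equiv, added in portions); 9 (E)-3-(dimethylamino)-1-(2-hydroxy-4-methoxyphenyl)prop-2-en-1-one (2.5 equiv)
Product: 11 tetra-O-methylbisoflavolin C (7-methoxy-8-[2-methoxy-5-(7-methoxy-4-oxo-4H-chromen-3-yl)phenyl]-3-(4-methoxyphenyl)-4H-chromen-4-one; axis unresolved), via 2-(dimethylamino)isoflavanone aminal 10 (not isolated)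
Conditions: Ru(bpy)3Cl2 (2 mol %), degassed MeCN, blue LEDs (455 nm), 20 °C
Reagents that add atoms: none
Why: Excited divalent ruthenium reduces diazonium salt 7 to an aryl radical with loss of N2; this radical adds to the α-carbon of enaminone 9 (future C3) to give an α-amino radical, which trivalent ruthenium (or a second diazonium ion in a chain) oxidizes to an iminium ion. The closest known reaction type is the visible-light Meerwein-type arylation of ortho-hydroxyaryl enaminones with arenediazonium salts, which gives isoflavones directly. Ring C closes by 6-exo-trig addition of the ring A phenol oxygen to the iminium carbon (future C2) to give aminal 10, and β-elimination of HNMe2 then installs the C2=C3 double bond of the 4-pyranone. The two sp3 centres of 10 are erased in this elimination, so no stereocentre is created, and the axis is not touched. The step needs C-arylation at the α-carbon instead of ionic azo coupling and must spare the finished isoflavone: the first is favoured by the donor amino group, which makes α-attack the only route to a stabilized radical, and by the para-methoxy group, which makes 7 a weak electrophile for azo coupling; the second by the excess of the far more electron-rich enaminone and by the position of the radical carbon, meta to the axis and out of reach of ring A' for a Pschorr-type closure.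

Step 8
Reactants: 11 tetra-O-methylbisoflavolin C
Product: 12 (M)-bisoflavolin C
Conditions: BBr3 (12 equiv), CH2Cl2, −78 °C to rt; MeOH then H2O, 0 °C; then HPLC on cellulose tris(3,5-dimethylphenylcarbamate), 5 °C
Reagents that add atoms: none
Why: Lewis-acid cleavage of aryl methyl ethers with BBr3 is the standard end game for polymethylated biflavonoids and leaves both pyranones intact; no reagent controls the axis, so the (M) form is taken from the atropisomer pair on the chiral phase and identified by its circular dichroism, while the (P) form is re-equilibrated by warming and recycled.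

**Compound list**
1 | formononetin, 7-hydroxy-3-(4-methoxyphenyl)-4H-chromen-4-one | COc1ccc(cc1)-c1coc2cc(O)ccc2c1=O | starting material
2 | 7-hydroxy-8-iodo-3-(4-methoxyphenyl)-4H-chromen-4-one | COc1ccc(cc1)-c1coc2c(I)c(O)ccc2c1=O | intermediate
3 | 8-iodo-7-methoxy-3-(4-methoxyphenyl)-4H-chromen-4-one | COc1ccc(cc1)-c1coc2c(I)c(OC)ccc2c1=O | intermediate
4 | (2-methoxy-5-nitrophenyl)boronic acid | COc1ccc(cc1B(O)O)[N+](=O)[O-] | starting material
5 | 7-methoxy-8-(2-methoxy-5-nitrophenyl)-3-(4-methoxyphenyl)-4H-chromen-4-one (axis unresolved) | COc1ccc(cc1)-c1coc2c(-c3cc(ccc3OC)[N+](=O)[O-])c(OC)ccc2c1=O | intermediate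
6 | 8-(5-amino-2-methoxyphenyl)-7-methoxy-3-(4-methoxyphenyl)-4H-chromen-4-one (axis unresolved) | COc1ccc(cc1)-c1coc2c(-c3cc(N)ccc3OC)c(OC)ccc2c1=O | intermediate
7 | 4-methoxy-3-[7-methoxy-3-(4-methoxyphenyl)-4-oxo-4H-chromen-8-yl]benzenediazonium tetrafluoroborate (axis unresolved) | COc1ccc(cc1)-c1coc2c(-c3cc(ccc3OC)[N+]#N)c(OC)ccc2c1=O.F[B-](F)(F)F | intermediate
8 | paeonol, 1-(2-hydroxy-4-methoxyphenyl)ethan-1-one | CC(=O)c1ccc(OC)cc1O | starting material
9 | (E)-3-(dimethylamino)-1-(2-hydroxy-4-methoxyphenyl)prop-2-en-1-one | CN(C)/C=C/C(=O)c1ccc(OC)cc1O | intermediate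
10 | 2-(dimethylamino)-7-methoxy-3-{4-methoxy-3-[7-methoxy-3-(4-methoxyphenyl)-4-oxo-4H-chromen-8-yl]phenyl}chroman-4-one (mixture of diastereomers at C2 and C3, not isolated) | CN(C)C1Oc2cc(OC)ccc2C(=O)C1c1ccc(OC)c(-c2c(OC)ccc3c(=O)c(-c4ccc(OC)cc4)coc23)c1 | intermediate
11 | tetra-O-methylbisoflavolin C, 7-methoxy-8-[2-methoxy-5-(7-methoxy-4-oxo-4H-chromen-3-yl)phenyl]-3-(4-methoxyphenyl)-4H-chromen-4-one (axis unresolved) | O=c1c(-c2ccc(OC)c(-c3c(OC)ccc4c(=O)c(-c5ccc(OC)cc5)coc34)c2)coc2cc(OC)ccc12 | intermediate
12 | (M)-bisoflavolin C, 7-hydroxy-8-[2-hydroxy-5-(7-hydroxy-4-oxo-4H-chromen-3-yl)phenyl]-3-(4-hydroxyphenyl)-4H-chromen-4-one, (M) at the C3'–C8'' axis | O=c1c(-c2ccc(O)c(-c3c(O)ccc4c(=O)c(-c5ccc(O)cc5)coc34)c2)coc2cc(O)ccc12 | target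

**Step count and risks**

Total step count: 8. Longest linear sequence: 7 (steps 1, 2, 3, 4, 5, 7, 8 from formononetin).

Steps most likely to fail:

Step 7. Ionic azo coupling of the diazonium cation at the enaminone α-carbon, or hydrogen-atom abstraction by the aryl radical (hydrodediazoniation), may outrun the radical C-arylation. The fallback sets out from diazonium salt 7 and enaminone 9 and comes back at tetramethyl ether 11, making the same bond by two-electron cross-coupling onto a preformed ring C. Salt 7 is converted by Sandmeyer-type borylation (B2pin2, eosin Y, MeCN, visible light, rt) into aryl pinacol boronate F1. Enaminone 9 is cyclized with I2 (CHCl3, rt) to 3-iodo-7-methoxychromone F2. Suzuki–Miyaura coupling of the two (PdCl2(dppf), K2CO3, dioxane/H2O, 80 °C) should then give 11.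

Step 3. Protodeboronation of the electron-poor, ortho-alkoxy boronic acid may outrun transmetalation at the crowded C8'' palladium centre, and hydroxide may open ring C' at C2''. The fallback sets out from iodide 3 and comes back at aniline 6, bypassing 5; the nitrogen is brought in by C–N coupling instead of being carried as a nitro group. Iodide 3 is coupled with commercial (5-chloro-2-methoxyphenyl)boronic acid (COc1ccc(Cl)cc1B(O)O; Pd(PPh3)4, K2CO3, DME/H2O, 85 °C, where the aryl chloride stays inert) to give chloro biaryl F3. Buchwald–Hartwig amination with benzophenone imine (Pd2(dba)3, XPhos, Cs2CO3, dioxane, 100 °C) gives N-(diphenylmethylene)aniline F4. Hydrolysis (1 M HCl, THF, rt) releases 6.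

Step 8. The atropisomers may co-elute on the chiral phase, or the axis may rotate during isolation. The fallback sets out from the unresolved atropisomer pair of 12 (after the BBr3 demethylation) and comes back at 12, replacing chromatography on a chiral phase by covalent diastereomers. All four phenols are acylated with (1R,2S,5R)-menthyl chloroformate (ClC(=O)O[C@H]1[C@H](C(C)C)CC[C@@H](C)C1; Et3N, DMAP, CH2Cl2, 0 °C) to give tetrakis(menthyl carbonate) F5 as two diastereomers that differ only at the axis, whose barrier is raised by the two carbonates flanking it. The diastereomers are separated on silica gel or by crystallization. Methanolysis of the (M) diastereomer (K2CO3, MeOH, 0 °C) returns 12.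

**Further compounds**
F1 | step 7 | 7-methoxy-8-[2-methoxy-5-(4,4,5,5-tetramethyl-1,3,2-dioxaborolan-2-yl)phenyl]-3-(4-methoxyphenyl)-4H-chromen-4-one | COc1ccc(cc1)-c1coc2c(-c3cc(ccc3OC)B4OC(C)(C)C(C)(C)O4)c(OC)ccc2c1=O
F2 | step 7 | 3-iodo-7-methoxy-4H-chromen-4-one | COc1ccc2c(c1)occ(I)c2=O
F3 | step 3 | 8-(5-chloro-2-methoxyphenyl)-7-methoxy-3-(4-methoxyphenyl)-4H-chromen-4-one | COc1ccc(cc1)-c1coc2c(-c3cc(Cl)ccc3OC)c(OC)ccc2c1=O
F4 | step 3 | 8-{5-[(diphenylmethylidene)amino]-2-methoxyphenyl}-7-methoxy-3-(4-methoxyphenyl)-4H-chromen-4-one | COc1ccc(cc1)-c1coc2c(-c3cc(N=C(c4ccccc4)c4ccccc4)ccc3OC)c(OC)ccc2c1=O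
F5 | step 8 | (M)-bisoflavolin C tetrakis[(1R,2S,5R)-menthyl carbonate] | O=c1c(-c2ccc(OC(=O)O[C@H]6[C@H](C(C)C)CC[C@@H](C)C6)c(-c3c(OC(=O)O[C@H]7[C@H](C(C)C)CC[C@@H](C)C7)ccc4c(=O)c(-c5ccc(OC(=O)O[C@H]8[C@H](C(C)C)CC[C@@H](C)C8)cc5)coc34)c2)coc2cc(OC(=O)O[C@H]9[C@H](C(C)C)CC[C@@H](C)C9)ccc12
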